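**Plan**

- Retrosynthesis: remove the three MOM ethers; cut the C2–C1' bond of the flavanone (aryl 1,4-addition to a chromone); open the pyranone ring (O1–C2 and C2–C3) back to an o-hydroxyacetophenone; cut the acetyl–ring A bond and N–CH3; finally cut the bond from piperidine C2 to ring A together with the ring N–CH2 bond, which leads back to cyclopentanone oxime and a phloroglucinol triether.
- Enabling feature: piperidine C2 carries both N1 and C6 of ring A, so it corresponds to the imine carbon of a 2-aryl-3,4,5,6-tetrahydropyridine. That carbon is the nitrilium carbon left by a C-to-N shift in cyclopentanone oxime. C6 of ring A lies between the oxygen-bearing carbons C5 and C7, so its carbanion is available by doubly ortho-directed lithiation.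
- Forward order: ring A (phloroglucinol, oxygens differentiated as MOM/MOM/Bn) → ring enlargement of the cyclopentane with nitrogen insertion and aryl capture gives the six-membered azacycle → reduction and N-methylation → acetylation and unmasking of the future O1 → pyranone ring C → ring B by conjugate addition → deprotection.
- Regiochemistry (6- versus 8-substitution): the benzyl-marked oxygen para to the piperidinyl carbon is the only phenol free at ring closure, so it becomes O1.
- Stereochemistry: piperidine C2 (R) comes from catalytic asymmetric hydrogenation of the cyclic imine; flavanone C2 (S) comes from catalyst-controlled asymmetric 1,4-addition. The two centres are remote and are set independently.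

Key step: step 4

Assumption: the sense of induction of the titanocene and rhodium catalysts is taken from the parent 2-phenyl cyclic imine and cyclic enone cases; if a model run shows the opposite sense, the antipode of the ligand is used.

**Step 1**
Reactants: 1 phloroglucinol
Product: 2 3,5-bis(methoxymethoxy)phenol
Conditions: MOMCl (2.0 equiv), i-Pr2NEt, CH2Cl2–DMF, 0 °C to rt; chromatographic separation from mono- and tris-ether
Reagents that add atoms: chloromethyl methyl ether, COCCl
Why: Williamson-type O-alkylation with the hard electrophile MOMCl is O-selective on phloroglucinol, and with two equivalents the bis-ether should be the main part of a statistical mixture whose mono-ether can be recycled.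

**Step 2**
Reactants: 2 3,5-bis(methoxymethoxy)phenol
Product: 3 1-(benzyloxy)-3,5-bis(methoxymethoxy)benzene
Conditions: BnBr, K2CO3, DMF, rt
Reagents that add atoms: benzyl bromide, BrCc1ccccc1
Why: Williamson ether synthesis on the single free phenol marks, with an orthogonal benzyl group, the oxygen that later becomes O1 of the pyranone ring.

**Step 3**
Reactants: 4 cyclopentanone oxime
Product: 5 cyclopentanone O-(methylsulfonyl)oxime
Conditions: MsCl, Et3N, CH2Cl2, −20 °C; used without storage
Reagents that add atoms: methanesulfonyl chloride, CS(Cl)(=O)=O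
Why: O-sulfonylation of the oxime gives the Beckmann substrate, and because the ketoxime is symmetric its geometry has no bearing on which carbon migrates.

**Step 4**
Reactants: 3 1-(benzyloxy)-3,5-bis(methoxymethoxy)benzene; 5 cyclopentanone O-(methylsulfonyl)oxime
Product: 8 6-[4-(benzyloxy)-2,6-bis(methoxymethoxy)phenyl]-2,3,4,5-tetrahydropyridine, via aryllithium 6 (not isolated), via aryl(diethyl)alane 7 (not isolated)
Conditions: n-BuLi, Et2O, 0 °C; Et2AlCl, −78 to 0 °C; then 5 (0.5 equiv relative to 7; surplus 7 returns 3 on work-up), CH2Cl2, −78 °C to rt; aq. NaOH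
Reagents that add atoms: none
Why: Proposed new method: the Lewis acidic aluminium of 7 binds the mesylate oxygen of 5, and the ring C–C bond anti to the N–O bond shifts to nitrogen as mesylate leaves (Beckmann rearrangement), which turns the cyclopentylidene ring into a six-membered cyclic nitrilium ion paired with the aluminate [ArEt2Al(OMs)]−; the aryl group, as the sp2 ligand of that ate complex, is then delivered to the nitrilium carbon and gives the C-aryl imine. The closest known reaction type is the organoaluminium-promoted Beckmann rearrangement–alkylation of ketoxime sulfonates with trialkyl- and alkynyl(dialkyl)aluminium reagents; transfer of a 2,6-dioxygenated aryl group is the extension. No ring is closed by cyclisation: the tetrahydropyridine ring arises by ring enlargement, through the 1,2-shift of a ring CH2 of the cyclopentane from carbon to nitrogen, and the new C–C bond is exocyclic. No stereocentre is formed, so the imine carbon stays prochiral for step 5. The step needs aryl rather than ethyl transfer, a single addition and the correct aryl carbon: sp2 groups leave aluminium faster than ethyl, the hindered ketimine–aluminium complex should not accept a second aryl group, the symmetric oxime has no cation-stabilising substituent that could divert it to fragmentation, and the aryl carbon was fixed by lithiation between the two OMOM groups of 3.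

**Step 5**
Reactants: 8 6-[4-(benzyloxy)-2,6-bis(methoxymethoxy)phenyl]-2,3,4,5-tetrahydropyridine
Product: 9 (2R)-2-[4-(benzyloxy)-2,6-bis(methoxymethoxy)phenyl]piperidine
Conditions: H2 (35 bar), (R,R)-(EBTHI)TiCl2 (5 mol%; EBTHI = ethylene-1,2-bis(η5-4,5,6,7-tetrahydroinden-1-yl)), n-BuLi (10 mol%), PhSiH3 (15 mol%), THF, 65 °C
Reagents that add atoms: none
Why: Titanocene-hydride-catalysed asymmetric hydrogenation of a 2-substituted cyclic imine, in which the C2-symmetric trivalent titanium hydride inserts the geometrically fixed C=N bond from one face by telling the ring CH2 side from the aryl side, so that the (R,R) catalyst is expected to set piperidine C2 as R while leaving the benzyl and MOM ethers untouched.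

**Step 6**
Reactants: 9 (2R)-2-[4-(benzyloxy)-2,6-bis(methoxymethoxy)phenyl]piperidine
Product: 10 (2R)-2-[4-(benzyloxy)-2,6-bis(methoxymethoxy)phenyl]-1-methylpiperidine
Conditions: aq. HCHO, NaBH(OAc)3, ClCH2CH2Cl, rt
Reagents that add atoms: formaldehyde, C=O
Why: Reductive amination with a triacetoxyborohydride installs the N-methyl group without touching the benzylic stereocentre, and the intermediate iminium cannot close onto the arene (Pictet–Spengler) because both ortho positions carry OMOM groups.

**Step 7**
Reactants: 10 (2R)-2-[4-(benzyloxy)-2,6-bis(methoxymethoxy)phenyl]-1-methylpiperidine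
Product: 12 1-{6-(benzyloxy)-2,4-bis(methoxymethoxy)-3-[(2R)-1-methylpiperidin-2-yl]phenyl}ethan-1-one, via aryllithium 11 (not isolated)
Conditions: n-BuLi, THF, −20 to 0 °C; then MeC(O)N(OMe)Me, −78 °C to rt; H2O
Reagents that add atoms: N-methoxy-N-methylacetamide, CC(=O)N(C)OC
Why: Directed ortho-metalation by the OMOM group (assisted by OBn) followed by Weinreb ketone synthesis stops at the ketone through the chelated tetrahedral adduct, and since the two free ring positions are interchanged by rotation about the aryl–piperidine bond only one ketone can form.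

**Step 8**
Reactants: 12 1-{6-(benzyloxy)-2,4-bis(methoxymethoxy)-3-[(2R)-1-methylpiperidin-2-yl]phenyl}ethan-1-one
Product: 13 1-{6-hydroxy-2,4-bis(methoxymethoxy)-3-[(2R)-1-methylpiperidin-2-yl]phenyl}ethan-1-one
Conditions: H2 (1 atm), Pd/C, EtOAc–MeOH, rt
Reagents that add atoms: none
Why: Hydrogenolysis of the benzyl aryl ether frees only the phenol para to the piperidinyl carbon and ortho to the acetyl group, while the MOM ethers, the electron-rich di-ortho-substituted ketone and the hindered benzylic C–N bond should survive these mild neutral conditions.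

**Step 9**
Reactants: 13 1-{6-hydroxy-2,4-bis(methoxymethoxy)-3-[(2R)-1-methylpiperidin-2-yl]phenyl}ethan-1-one
Product: 15 5,7-bis(methoxymethoxy)-6-[(2R)-1-methylpiperidin-2-yl]-4H-chromen-4-one, via enaminone 14 (not isolated)
Conditions: Me2NCH(OMe)2, toluene, 95 °C; then SiO2, CHCl3, 60 °C
Reagents that add atoms: N,N-dimethylformamide dimethyl acetal, COC(OC)N(C)C
Why: The enaminone route to chromones (condensation of the methyl ketone, then 6-endo conjugate addition of the ortho phenol and loss of dimethylamine) closes the pyranone ring only through the one free phenol, which places the piperidine at C6 and not C8, and the near-neutral cyclisation spares the MOM ethers.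

**Step 10**
Reactants: 15 5,7-bis(methoxymethoxy)-6-[(2R)-1-methylpiperidin-2-yl]-4H-chromen-4-one; 16 [4-(methoxymethoxy)phenyl]boronic acid
Product: 17 (2S)-5,7-bis(methoxymethoxy)-2-[4-(methoxymethoxy)phenyl]-6-[(2R)-1-methylpiperidin-2-yl]-2,3-dihydro-4H-chromen-4-one
Conditions: [RhOH(cod)]2 (1.5 mol%), (S)-MeO-F12-BIPHEP (3.3 mol%), 16 (3 equiv), toluene–H2O 10:1, 40 °C
Reagents that add atoms: none
Why: Hayashi–Miyaura asymmetric 1,4-addition of an arylboronic acid to a chromone with the electron-poor ligand (S)-2,2'-bis[bis(3,4,5-trifluorophenyl)phosphino]-6,6'-dimethoxy-1,1'-biphenyl, in which the chiral aryl–rhodium species adds to one enantioface of C2=C3 and sets C2 as S under catalyst control (the remote piperidine centre has no influence), and the base-free medium avoids ring opening of the flavanone.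

**Step 11**
Reactants: 17 (2S)-5,7-bis(methoxymethoxy)-2-[4-(methoxymethoxy)phenyl]-6-[(2R)-1-methylpiperidin-2-yl]-2,3-dihydro-4H-chromen-4-one
Product: 18 (2S)-5,7-dihydroxy-2-(4-hydroxyphenyl)-6-[(2R)-1-methylpiperidin-2-yl]-2,3-dihydro-4H-chromen-4-one
Conditions: HCl (3 M in MeOH), 40 °C; then aq. NaHCO3 to pH 8
Reagents that add atoms: none
Why: Acid-catalysed acetal exchange with methanol removes the three MOM ethers, and the flavanone C2 centre should hold because its epimerisation runs through base-induced retro-oxa-Michael opening, which mild acid and a careful neutralisation avoid.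

**Compound list**

1 | phloroglucinol (benzene-1,3,5-triol) | Oc1cc(O)cc(O)c1 | starting material
2 | 3,5-bis(methoxymethoxy)phenol | COCOc1cc(O)cc(OCOC)c1 | intermediate
3 | 1-(benzyloxy)-3,5-bis(methoxymethoxy)benzene | COCOc1cc(OCc2ccccc2)cc(OCOC)c1 | intermediate
4 | cyclopentanone oxime | ON=C1CCCC1 | starting material
5 | cyclopentanone O-(methylsulfonyl)oxime | CS(=O)(=O)ON=C1CCCC1 | intermediate
6 | [4-(benzyloxy)-2,6-bis(methoxymethoxy)phenyl]lithium | [Li]c1c(OCOC)cc(OCc2ccccc2)cc1OCOC | intermediate
7 | [4-(benzyloxy)-2,6-bis(methoxymethoxy)phenyl]diethylaluminium | CC[Al](CC)c1c(OCOC)cc(OCc2ccccc2)cc1OCOC | intermediate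
8 | 6-[4-(benzyloxy)-2,6-bis(methoxymethoxy)phenyl]-2,3,4,5-tetrahydropyridine | COCOc1cc(OCc2ccccc2)cc(OCOC)c1C1=NCCCC1 | intermediate
9 | (2R)-2-[4-(benzyloxy)-2,6-bis(methoxymethoxy)phenyl]piperidine | N1CCCC[C@@H]1c1c(OCOC)cc(OCc2ccccc2)cc1OCOC | intermediate
10 | (2R)-2-[4-(benzyloxy)-2,6-bis(methoxymethoxy)phenyl]-1-methylpiperidine | CN1CCCC[C@@H]1c1c(OCOC)cc(OCc2ccccc2)cc1OCOC | intermediate
11 | {6-(benzyloxy)-2,4-bis(methoxymethoxy)-3-[(2R)-1-methylpiperidin-2-yl]phenyl}lithium | CN1CCCC[C@@H]1c1c(OCOC)c([Li])c(OCc2ccccc2)cc1OCOC | intermediate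
12 | 1-{6-(benzyloxy)-2,4-bis(methoxymethoxy)-3-[(2R)-1-methylpiperidin-2-yl]phenyl}ethan-1-one | CN1CCCC[C@@H]1c1c(OCOC)c(C(C)=O)c(OCc2ccccc2)cc1OCOC | intermediate
13 | 1-{6-hydroxy-2,4-bis(methoxymethoxy)-3-[(2R)-1-methylpiperidin-2-yl]phenyl}ethan-1-one | CN1CCCC[C@@H]1c1c(OCOC)c(C(C)=O)c(O)cc1OCOC | intermediate
14 | (E)-3-(dimethylamino)-1-{6-hydroxy-2,4-bis(methoxymethoxy)-3-[(2R)-1-methylpiperidin-2-yl]phenyl}prop-2-en-1-one | CN1CCCC[C@@H]1c1c(OCOC)c(C(=O)/C=C/N(C)C)c(O)cc1OCOC | intermediate
15 | 5,7-bis(methoxymethoxy)-6-[(2R)-1-methylpiperidin-2-yl]-4H-chromen-4-one | CN1CCCC[C@@H]1c1c(OCOC)cc2c(c1OCOC)C(=O)C=CO2 | intermediate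
16 | [4-(methoxymethoxy)phenyl]boronic acid | COCOc1ccc(B(O)O)cc1 | starting material
17 | (2S)-5,7-bis(methoxymethoxy)-2-[4-(methoxymethoxy)phenyl]-6-[(2R)-1-methylpiperidin-2-yl]-2,3-dihydro-4H-chromen-4-one | CN1CCCC[C@@H]1c1c(OCOC)cc2c(c1OCOC)C(=O)C[C@@H](c1ccc(OCOC)cc1)O2 | intermediate
18 | (2S)-5,7-dihydroxy-2-(4-hydroxyphenyl)-6-[(2R)-1-methylpiperidin-2-yl]-2,3-dihydro-4H-chromen-4-one | CN1CCCC[C@@H]1c1c(O)cc2c(c1O)C(=O)C[C@@H](c1ccc(O)cc1)O2 | target

Total step count: 11. Longest linear sequence: 10 steps (steps 1, 2 and 4 to 11, from phloroglucinol); step 3 is a one-step side branch.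

**Steps most likely to fail**

Step 4 (Proposed new method). The aryl group may fail to leave the hindered, internally chelated alane, so that ethyl transfer, simple recovery of the arene or hydrolysis of the nitrilium to the lactam takes over. The fallback keeps the ring enlargement but separates it from the C–C bond formation, using known reaction types. It sets out from 5: the established organoaluminium-promoted Beckmann rearrangement with thiolate capture (i-Bu2AlSMe, prepared from i-Bu2AlH and MeSH, CH2Cl2, −78 °C to rt) should give the cyclic thioimidate 6-(methylsulfanyl)-2,3,4,5-tetrahydropyridine F1. Aryllithium 6, generated from 3 as in step 4 but in THF, is then added at −78 °C to rt; addition to the C=N bond and loss of lithium methanethiolate (addition–elimination at an imidate carbon, as with lactim ethers) brings the route back at 8.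

Step 5. Insertion of the crowded C=N bond, whose di-ortho-substituted aryl group is twisted out of conjugation, may be slow or show poor facial selectivity. The fallback replaces catalytic induction by a classical resolution. It sets out from 8: NaBH4 in MeOH should give racemic 2-[4-(benzyloxy)-2,6-bis(methoxymethoxy)phenyl]piperidine F2. Crystallisation with O,O'-di-p-toluoyltartaric acid (one enantiomer, chosen by screening for the less soluble salt of the R amine) should give the diastereomerically pure salt of the (2R)-amine with the tartaric acid derivative F3. Treatment of that salt with aq. NaOH releases 9, where the route is rejoined.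

Step 10. Conversion may be low, the facial selectivity poor on the hindered, amine-bearing 5-alkoxychromone, or C2 may epimerise through ring opening. The fallback gives up catalyst control and uses the fixed piperidine centre to make the C2 epimers separable diastereomers. It sets out from 13: Claisen–Schmidt condensation with 4-(methoxymethoxy)benzaldehyde (KOH, EtOH, rt) should give (E)-1-{6-hydroxy-2,4-bis(methoxymethoxy)-3-[(2R)-1-methylpiperidin-2-yl]phenyl}-3-[4-(methoxymethoxy)phenyl]prop-2-en-1-one F4. Oxa-Michael closure (NaOAc, EtOH, reflux) then gives 17 together with its (2R)-flavanone epimer F5. The two are separated by chromatography or crystallisation, and the unwanted epimer is re-equilibrated through the chalcone under the same conditions. The route is rejoined at 17.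

**Further compounds**

F1 | step 4 | 6-(methylsulfanyl)-2,3,4,5-tetrahydropyridine | CSC1=NCCCC1
F2 | step 5 | racemic 2-[4-(benzyloxy)-2,6-bis(methoxymethoxy)phenyl]piperidine | COCOc1cc(OCc2ccccc2)cc(OCOC)c1C1CCCCN1
F3 | step 5 | (2R)-2-[4-(benzyloxy)-2,6-bis(methoxymethoxy)phenyl]piperidine O,O'-di-p-toluoyltartaric acid salt (the SMILES omits the configuration of the acid) | N1CCCC[C@@H]1c1c(OCOC)cc(OCc2ccccc2)cc1OCOC.C(C(C(=O)O)OC(=O)c1ccc(C)cc1)(C(=O)O)OC(=O)c1ccc(C)cc1
F4 | step 10 | (E)-1-{6-hydroxy-2,4-bis(methoxymethoxy)-3-[(2R)-1-methylpiperidin-2-yl]phenyl}-3-[4-(methoxymethoxy)phenyl]prop-2-en-1-one | CN1CCCC[C@@H]1c1c(OCOC)c(C(=O)/C=C/c2ccc(OCOC)cc2)c(O)cc1OCOC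
F5 | step 10 | (2R)-5,7-bis(methoxymethoxy)-2-[4-(methoxymethoxy)phenyl]-6-[(2R)-1-methylpiperidin-2-yl]-2,3-dihydro-4H-chromen-4-one | CN1CCCC[C@@H]1c1c(OCOC)cc2c(c1OCOC)C(=O)C[C@H](c1ccc(OCOC)cc1)O2
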